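## Retrosynthetic overview

1. The quinone is unmasked last: the 3-methylbutylamino group replaces the methoxy group of a 2-hydroxy-5-methoxyquinone, which comes from the 2,5-dimethoxyquinone by selective saponification and from a 2,3,5,6-tetramethoxyphenyl group (carried from step 1) by ceric oxidation.
2. The C5=C6 alkene comes from a C6 ketone (axial alcohol, anti elimination) and the C8 methyl from cuprate addition to a C7=C8 enone, which leaves a cis-fused bicyclic enone.
3. The route rests on ring A: the methylenes C1–C3 and the gem-dimethyl carbon C4 are attached to ring B at C10 and C5, the β- and α-carbons of the C6 enone. Cutting C1–C10 and C4–C5 gives a 4-methylpenta-1,3-diene unit and one of the two enantiotopic arms of achiral 4-methyl-4-(arylmethyl)cyclohexa-2,5-dienone; a chiral Lewis acid chooses the arm and sets C9 and C10.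
4. The diene is used as its 2-silyloxy derivative. The cis terminal methyl makes the parent diene reluctant to become s-cis; the silyloxy group makes C1 an enol ether carbon and lets C4–C5 form by closure of an enolate onto an enone. The extra C2 oxygen is removed through the enol triflate.
5. Ring order: arene (bought), ring B (Robinson annulation, then dehydrogenation to the dienone), ring A (key step), quinone last.

Key step: step 7

Numbering and faces: terpenoid numbering is used for the bicyclic core (ring A = C1–C5 and C10, ring B = C5–C10, C11 = benzylic CH2 on C9); β is the face of ring B that carries the C9 methyl group, α the opposite face. Ar = 2,3,5,6-tetramethoxyphenyl.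

Assumption: the (S)-oxazaborolidinium ion is taken to activate the arm that leads to the (5R,9R,10R) adduct; its sense of induction on a cross-conjugated dienone is not established, and the (R)-catalyst would be used if it engages the other arm.

## Route

Step 1
Reactants: 1 1,2,4,5-tetramethoxybenzene
Product: 3 2,3,5,6-tetramethoxybenzaldehyde, via aryllithium 2 (not isolated)
Conditions: n-BuLi, TMEDA, THF, 0 °C to rt; DMF, −78 °C to rt; aq. NH4Cl
Reagents that add atoms: N,N-dimethylformamide, CN(C)C=O
Why: Directed ortho-lithiation removes the ring hydrogen flanked by two methoxy groups and the aryllithium is formylated by DMF.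

Step 2
Reactants: 3 2,3,5,6-tetramethoxybenzaldehyde; 4 propanal
Product: 5 (E)-2-methyl-3-(2,3,5,6-tetramethoxyphenyl)prop-2-enal
Conditions: KOH, MeOH/H2O, 0 °C to rt, slow addition of 4
Reagents that add atoms: none
Why: Crossed aldol (Claisen–Schmidt) condensation, in which the non-enolisable aryl aldehyde accepts the propanal enolate and dehydration gives the conjugated enal.

Step 3
Reactants: 5 (E)-2-methyl-3-(2,3,5,6-tetramethoxyphenyl)prop-2-enal
Product: 6 2-methyl-3-(2,3,5,6-tetramethoxyphenyl)propanal (racemic)
Conditions: H2 (1 atm), 5% Pd/C, EtOAc, rt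
Reagents that add atoms: none
Why: Catalytic hydrogenation of the conjugated C=C bond is much faster than reduction of the aldehyde or the arene.

Step 4
Reactants: 6 2-methyl-3-(2,3,5,6-tetramethoxyphenyl)propanal; 7 but-3-en-2-one (methyl vinyl ketone)
Product: 10 4-methyl-4-[(2,3,5,6-tetramethoxyphenyl)methyl]cyclohex-2-en-1-one (racemic), via pyrrolidine enamine 8 (not isolated), via keto aldehyde 9 (not isolated)
Conditions: pyrrolidine (1.1 equiv), toluene, reflux (Dean–Stark); 7, rt to 60 °C; then AcOH, NaOAc, H2O, reflux
Reagents that add atoms: none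
Why: Stork enamine Robinson annulation, in which the enamine of the α-branched aldehyde adds to the enone (Michael addition) and intramolecular aldol condensation of the 1,5-keto aldehyde closes ring B; the quaternary carbon is racemic here and becomes a prochiral centre in 12.

Step 5
Reactants: 10 4-methyl-4-[(2,3,5,6-tetramethoxyphenyl)methyl]cyclohex-2-en-1-one
Product: 12 4-methyl-4-[(2,3,5,6-tetramethoxyphenyl)methyl]cyclohexa-2,5-dien-1-one (achiral), via silyl dienol ether 11 (not isolated)
Conditions: LiN(i-Pr)2, THF, −78 °C; Me3SiCl; then Pd(OAc)2 (1.1 equiv), MeCN, rt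
Reagents that add atoms: none
Why: Saegusa–Ito oxidation, in which kinetic α′-deprotonation gives the cross-conjugated silyl dienol ether and Pd(OAc)2 dehydrogenates it to the symmetric dienone under conditions that should spare the electron-rich arene.

Step 6
Reactants: 13 4-methylpent-3-en-2-one (mesityl oxide)
Product: 15 4-methyl-2-(triisopropylsilyloxy)penta-1,3-diene, via lithium dienolate 14 (not isolated)
Conditions: LiN(i-Pr)2, THF, −78 °C; i-Pr3SiOSO2CF3, −78 to 0 °C
Reagents that add atoms: triisopropylsilyl trifluoromethanesulfonate, CC(C)[Si](OS(=O)(=O)C(F)(F)F)(C(C)C)C(C)C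
Why: Kinetic deprotonation of the enone at the α′-methyl group followed by O-silylation gives the cross-conjugated 2-silyloxydiene.

Step 7
Reactants: 12 4-methyl-4-[(2,3,5,6-tetramethoxyphenyl)methyl]cyclohexa-2,5-dien-1-one; 15 4-methyl-2-(triisopropylsilyloxy)penta-1,3-diene
Product: 16 cis-fused (5R,9R,10R) bicyclic enone: C6 ketone, C7=C8, C2=C3 with OSi(i-Pr)3 on C2, gem-dimethyl C4, C9 β-methyl and α-CH2Ar, H5 and H10 both α
Conditions: (S)-1-(2-methylphenyl)-3,3-diphenyltetrahydro-1H,3H-pyrrolo[1,2-c][1,3,2]oxazaborole (C24H24BNO, 20 mol %), (CF3SO2)2NH (18 mol %), CH2Cl2, −78 to −40 °C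
Reagents that add atoms: none
Why: Proposed new method: the cationic oxazaborolidinium ion binds one carbonyl lone pair of 12 and so activates one enone arm; the enol ether carbon C1 of 15 adds to its β-carbon C10 (Mukaiyama–Michael), and the boron enolate carbon C5 then closes onto the dimethyl-substituted terminus C4 of the silyl-activated enone, so ring A forms by a stepwise or highly asynchronous [4+2] (six-membered ring, enolate-onto-enone closure) that does not need the s-cis diene and joins one molecule of each partner with all atoms retained. The closest known reactions are strong-Lewis-acid cycloadditions of hindered 2-silyloxydienes with cyclohexenones and oxazaborolidinium-catalysed Diels–Alder reactions of enones and quinones; use of such a catalyst to tell apart the two arms of a 4,4-disubstituted cyclohexadienone has not been shown. C9 becomes a stereocentre through the choice of arm (catalyst control), C10 is set by approach of the diene on the face of the small C9 methyl group, anti to the arylmethyl group (substrate control), and C5 follows from closure on the same face, which gives the cis ring fusion. The step needs arm and face selectivity at once: the catalyst shields one face of whichever arm it holds, and only for one arm is the open face also the methyl face of the substrate, so the matched pathway should dominate. Regiochemistry is fixed by the diene polarity (C1 nucleophilic; silyloxy carbon para and dimethyl terminus ortho to the carbonyl-bearing carbon).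

Step 8
Reactants: 16 silyl enol ether adduct
Product: 17 the corresponding C2 enol triflate (C2=C3 with OSO2CF3 on C2; otherwise as 16)
Conditions: CsF, PhN(SO2CF3)2, DME, rt
Reagents that add atoms: N-phenylbis(trifluoromethanesulfonimide), O=S(=O)(N(c1ccccc1)S(=O)(=O)C(F)(F)F)C(F)(F)F
Why: Fluoride cleaves the silyl enol ether and the caesium enolate is trapped in situ as the enol triflate, keeping the double bond at C2=C3.

Step 9
Reactants: 17 enol triflate
Product: 18 (5R,9R,10R) cis-fused enone with C2=C3 alkene: C6 ketone, C7=C8, gem-dimethyl C4, C9 β-methyl and α-CH2Ar, H5 and H10 α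
Conditions: Pd(OAc)2 (5 mol %), PPh3 (10 mol %), HCO2H, n-Bu3N, DMF, 60 °C
Reagents that add atoms: none
Why: Palladium-catalysed formate reduction of the enol triflate (oxidative addition to zerovalent palladium, hydride from formate, reductive elimination) removes the C2 oxygen and leaves the C2=C3 alkene.

Step 10
Reactants: 18 cis-fused enone
Product: 19 cis-fused ketone with 8β-methyl (C6 ketone, C7 methylene, C2=C3 alkene; C9, C10, C5 as in 18)
Conditions: Me2CuLi (from MeLi and CuI), Et2O, −78 to −30 °C; aq. NH4Cl
Reagents that add atoms: lithium dimethylcuprate, [Li+].C[Cu-]C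
Why: Gilman cuprate conjugate addition: in the favoured half-chair of the cis-fused enone the arylmethyl group on C9 is pseudoaxial on the α face, so axial attack at C8 should come from the β face, anti to it, placing the new methyl cis to the C9 methyl.

Step 11
Reactants: 19 cis-fused ketone with C2=C3 alkene
Product: 20 the ring A saturated cis-fused ketone (8β-methyl, H5 and H10 α)
Conditions: H2 (1 atm), 10% Pd/C, EtOAc, rt
Reagents that add atoms: none
Why: Heterogeneous hydrogenation saturates the cis-disubstituted ring A alkene and should leave the hindered ketone and the arene untouched.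

Step 12
Reactants: 20 cis-fused ketone
Product: 21 trans-fused ketone (H5 β, H10 α; 8β-methyl, 9β-methyl, 9α-CH2Ar)
Conditions: NaOMe, MeOH, 50 °C
Reagents that add atoms: none
Why: Base-mediated epimerisation at C5 through the enolate, under thermodynamic control: the cis isomer must hold either the C8 methyl syn-diaxial to C1 or the C9 methyl syn-diaxial to C4, and the trans isomer has neither clash.

Step 13
Reactants: 21 trans-fused ketone
Product: 22 axial 6α-alcohol (otherwise as 21)
Conditions: LiBH(s-Bu)3, THF, −78 to 0 °C; aq. NH4Cl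
Reagents that add atoms: none
Why: Bulky-hydride reduction: the axial path to C6 is blocked by the axial methyl on C4, so hydride should enter equatorially and give the axial alcohol.

Step 14
Reactants: 22 axial 6α-alcohol
Product: 24 C5=C6 alkene: 4,4,8β,9β-tetramethyl-9α-CH2Ar decalin with H10 α, via dichlorophosphate 23 (not isolated)
Conditions: POCl3, pyridine, 0 to 70 °C
Reagents that add atoms: none
Why: Dehydration by anti-periplanar E2 elimination of the dichlorophosphate: the axial leaving group and the axial tertiary H5 are trans-diaxial, and loss of H5 gives the more substituted alkene (Zaitsev), removing the C5 and C6 stereocentres.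

Step 15
Reactants: 24 tetramethoxyarene with C5=C6 alkene
Product: 25 2,5-dimethoxy-3-alkyl-1,4-benzoquinone (alkyl = C11 of the bicyclic core)
Conditions: (NH4)2Ce(NO3)6, MeCN/H2O, 0 °C
Reagents that add atoms: water, O
Why: Oxidative demethylation of one para-dimethoxy pair by tetravalent cerium gives the p-quinone, the carbonyl oxygens coming from water; the hindered alkene should survive.

Step 16
Reactants: 25 dimethoxyquinone
Product: 26 2-hydroxy-5-methoxy-3-alkyl-1,4-benzoquinone
Conditions: KOH, MeOH/H2O, rt; then aq. HCl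
Reagents that add atoms: potassium hydroxide, [K+].[OH-]
Why: Regioselective saponification of a vinylogous ester: hydroxide should displace the methoxy group next to the alkyl arm, which is twisted out of conjugation, and ionisation of the product as a vinylogous acid stops the second hydrolysis.

Step 17
Reactants: 26 hydroxymethoxyquinone; 27 3-methylbutan-1-amine
Product: 28 nakijiquinone M, (8S,9R,10S)
Conditions: NaHCO3, EtOH, rt
Reagents that add atoms: none
Why: Addition–elimination of the primary amine at the remaining vinylogous ester carbon exchanges methoxy for the amino group, while the ionised hydroxy group is not displaced.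

## Compound list

1 | 1,2,4,5-tetramethoxybenzene | COc1cc(OC)c(OC)cc1OC | starting material
2 | (2,3,5,6-tetramethoxyphenyl)lithium | [Li]c1c(OC)c(OC)cc(OC)c1OC | intermediate (not isolated)
3 | 2,3,5,6-tetramethoxybenzaldehyde | O=Cc1c(OC)c(OC)cc(OC)c1OC | intermediate
4 | propanal | CCC=O | starting material
5 | (E)-2-methyl-3-(2,3,5,6-tetramethoxyphenyl)prop-2-enal | O=C/C(C)=C/c1c(OC)c(OC)cc(OC)c1OC | intermediate
6 | 2-methyl-3-(2,3,5,6-tetramethoxyphenyl)propanal (racemic) | O=CC(C)Cc1c(OC)c(OC)cc(OC)c1OC | intermediate
7 | but-3-en-2-one | C=CC(C)=O | starting material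
8 | 1-[2-methyl-3-(2,3,5,6-tetramethoxyphenyl)prop-1-en-1-yl]pyrrolidine | CC(=CN1CCCC1)Cc1c(OC)c(OC)cc(OC)c1OC | intermediate (not isolated)
9 | 2-methyl-5-oxo-2-[(2,3,5,6-tetramethoxyphenyl)methyl]hexanal (racemic) | CC(=O)CCC(C)(C=O)Cc1c(OC)c(OC)cc(OC)c1OC | intermediate (not isolated)
10 | 4-methyl-4-[(2,3,5,6-tetramethoxyphenyl)methyl]cyclohex-2-en-1-one (racemic) | CC1(Cc2c(OC)c(OC)cc(OC)c2OC)C=CC(=O)CC1 | intermediate
11 | trimethyl({4-methyl-4-[(2,3,5,6-tetramethoxyphenyl)methyl]cyclohexa-1,5-dien-1-yl}oxy)silane | CC1(Cc2c(OC)c(OC)cc(OC)c2OC)C=CC(O[Si](C)(C)C)=CC1 | intermediate (not isolated)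
12 | 4-methyl-4-[(2,3,5,6-tetramethoxyphenyl)methyl]cyclohexa-2,5-dien-1-one (achiral) | CC1(Cc2c(OC)c(OC)cc(OC)c2OC)C=CC(=O)C=C1 | intermediate
13 | 4-methylpent-3-en-2-one | CC(=O)C=C(C)C | starting material
14 | lithium 4-methylpenta-1,3-dien-2-olate | [Li+].[O-]C(=C)C=C(C)C | intermediate (not isolated)
15 | 4-methyl-2-(triisopropylsilyloxy)penta-1,3-diene | C=C(O[Si](C(C)C)(C(C)C)C(C)C)C=C(C)C | intermediate
16 | (5R,9R,10R) cis-fused enone, C2 triisopropylsilyl enol ether (C2=C3), C6 ketone, C7=C8, 9β-Me, 9α-CH2Ar, H5 and H10 α | C[C@@]1(Cc2c(OC)c(OC)cc(OC)c2OC)C=CC(=O)[C@@H]2[C@H]1CC(O[Si](C(C)C)(C(C)C)C(C)C)=CC2(C)C | intermediate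
17 | as 16 with OSO2CF3 on C2 (enol triflate) | C[C@@]1(Cc2c(OC)c(OC)cc(OC)c2OC)C=CC(=O)[C@@H]2[C@H]1CC(OS(=O)(=O)C(F)(F)F)=CC2(C)C | intermediate
18 | (5R,9R,10R) cis-fused enone with C2=C3 alkene, C6 ketone, C7=C8, 9β-Me, 9α-CH2Ar, H5 and H10 α | C[C@@]1(Cc2c(OC)c(OC)cc(OC)c2OC)C=CC(=O)[C@@H]2[C@H]1CC=CC2(C)C | intermediate
19 | cis-fused C6 ketone, 8β-Me, 9β-Me, 9α-CH2Ar, H5 and H10 α, C2=C3 alkene | C[C@@]1(Cc2c(OC)c(OC)cc(OC)c2OC)[C@@H](C)CC(=O)[C@@H]2[C@H]1CC=CC2(C)C | intermediate
20 | cis-fused C6 ketone as 19 with saturated ring A | C[C@@]1(Cc2c(OC)c(OC)cc(OC)c2OC)[C@@H](C)CC(=O)[C@@H]2[C@H]1CCCC2(C)C | intermediate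
21 | trans-fused C6 ketone (H5 β, H10 α), 8β-Me, 9β-Me, 9α-CH2Ar | C[C@@]1(Cc2c(OC)c(OC)cc(OC)c2OC)[C@@H](C)CC(=O)[C@H]2[C@H]1CCCC2(C)C | intermediate
22 | trans-fused 6α-ol (axial OH), otherwise as 21 | C[C@@]1(Cc2c(OC)c(OC)cc(OC)c2OC)[C@@H](C)C[C@H](O)[C@H]2[C@H]1CCCC2(C)C | intermediate
23 | 6α-dichlorophosphate of 22 | C[C@@]1(Cc2c(OC)c(OC)cc(OC)c2OC)[C@@H](C)C[C@H](OP(=O)(Cl)Cl)[C@H]2[C@H]1CCCC2(C)C | intermediate (not isolated)
24 | C5=C6 alkene: 4,4,8β,9β-tetramethyl-9α-CH2Ar, H10 α | C[C@@]1(Cc2c(OC)c(OC)cc(OC)c2OC)[C@@H](C)CC=C2[C@H]1CCCC2(C)C | intermediate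
25 | 2,5-dimethoxy-3-(C11)-1,4-benzoquinone on the core of 24 | C[C@@]1(CC2=C(OC)C(=O)C=C(OC)C2=O)[C@@H](C)CC=C2[C@H]1CCCC2(C)C | intermediate
26 | 2-hydroxy-5-methoxy-3-(C11)-1,4-benzoquinone on the core of 24 | C[C@@]1(CC2=C(O)C(=O)C=C(OC)C2=O)[C@@H](C)CC=C2[C@H]1CCCC2(C)C | intermediate
27 | 3-methylbutan-1-amine | CC(C)CCN | starting material
28 | nakijiquinone M, (8S,9R,10S) | CC(C)CCNC1=CC(=O)C(O)=C(C[C@@]2(C)[C@@H]3CCCC(C)(C)C3=CC[C@@H]2C)C1=O | target

## Step count and risks

Total step count: 17. Longest linear sequence: 16 steps (steps 1–5 and 7–17); step 6 is a one-step branch.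

Steps most likely to fail:

1. Step 7 (proposed new method). Bond formation may stop after the first C–C bond without ring closure, closure may occur at the carbonyl carbon to give a four-membered ring, or the catalyst may fail to tell the two arms apart so that the enantiomeric excess is low. The fallback sets out from 12 and comes back to the route at 20. It uses the known copper-catalysed desymmetrisation of 4,4-disubstituted cyclohexadienones by dialkylzinc reagents: Cu(OTf)2 with the (S)-binaphthol bis[(R)-1-phenylethyl]amine phosphoramidite (C36H30NO2P) and bis(4-methylpent-3-en-1-yl)zinc (from 5-bromo-2-methylpent-2-ene by Mg insertion in THF and transmetallation with ZnCl2) should add the C1–C4 chain to one arm, anti to the arylmethyl group, giving the 5-(4-methylpent-3-enyl) enone F1. HCl in CH2Cl2 would add to the trisubstituted alkene to give the tertiary chloride F2. Me3SiOSO2CF3/Et3N would give the silyl dienol ether F3, and TiCl4 at −78 °C would ionise the chloride and close ring A at C5 by Lewis-acid α-tert-alkylation of the enol ether, giving the cis-fused enone with saturated ring A F4. Me2CuLi as in step 10 would then give 20.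

2. Step 10. Facial selectivity of the conjugate addition may be poor, because the β face that must be attacked is also screened by the axial C1 methylene of ring A. The fallback sets out from 18 and comes back at 19, and delivers the methyl carbon through a hydroxyl group. Luche reduction (NaBH4, CeCl3·7H2O, MeOH) should give the 6β-allylic alcohol F5 by hydride attack anti to ring A. Simmons–Smith cyclopropanation (Et2Zn, CH2I2, CH2Cl2) directed by the zinc alkoxide would give the β-cyclopropyl carbinol F6. Dess–Martin oxidation would give the cyclopropyl ketone F7, and Li in liquid NH3 would cleave the cyclopropane bond that overlaps the carbonyl π system (C7–CH2), leaving the methyl on the β face of C8 in 19. If the reduction gave the 6α-alcohol instead, Mitsunobu inversion would be needed first.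

3. Step 14. Elimination may run toward C7 instead of C5, or ionisation may set off a 1,2-shift from C4. The fallback sets out from 21 and comes back at 24, and fixes the regiochemistry by leaving C5–H as the only sp3 α-hydrogen. LiN(i-Pr)2/Me3SiCl would give the kinetic C6=C7 silyl enol ether F8, and Pd(OAc)2 in MeCN the trans-fused 8-methyl-7-en-6-one F9. KN(SiMe3)2 and PhN(SO2CF3)2 would then enolise toward C5 and give the 5,7-dien-6-yl triflate F10. Hydrogenation with [Ir(cod)(PCy3)(py)]PF6 in CH2Cl2 should reduce only the C7=C8 bond, from the α face anti to the axial C9 methyl, giving the 5-en-6-yl triflate F11 with the 8β-methyl restored. Pd(OAc)2/PPh3/HCO2H/n-Bu3N would then give 24.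

## Further compounds

F1 | step 7 | 4-methyl-5-(4-methylpent-3-en-1-yl)-4-[(2,3,5,6-tetramethoxyphenyl)methyl]cyclohex-2-en-1-one, side chain cis to the ring methyl | C[C@@]1(Cc2c(OC)c(OC)cc(OC)c2OC)C=CC(=O)C[C@H]1CCC=C(C)C
F2 | step 7 | 5-(4-chloro-4-methylpentyl) analogue of F1 | C[C@@]1(Cc2c(OC)c(OC)cc(OC)c2OC)C=CC(=O)C[C@H]1CCCC(C)(C)Cl
F3 | step 7 | trimethylsilyl dienol ether of F2 (C5=C6–O–Si, C7=C8) | C[C@@]1(Cc2c(OC)c(OC)cc(OC)c2OC)C=CC(O[Si](C)(C)C)=C[C@H]1CCCC(C)(C)Cl
F4 | step 7 | cis-fused enone as 18 with saturated ring A | C[C@@]1(Cc2c(OC)c(OC)cc(OC)c2OC)C=CC(=O)[C@@H]2[C@H]1CCCC2(C)C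
F5 | step 10 | 6β-allylic alcohol from 18 | C[C@@]1(Cc2c(OC)c(OC)cc(OC)c2OC)C=C[C@@H](O)[C@@H]2[C@H]1CC=CC2(C)C
F6 | step 10 | 7β,8β-methano 6β-alcohol | C[C@@]1(Cc2c(OC)c(OC)cc(OC)c2OC)[C@H]2C[C@H]2[C@@H](O)[C@@H]3[C@H]1CC=CC3(C)C
F7 | step 10 | 7β,8β-methano 6-ketone | C[C@@]1(Cc2c(OC)c(OC)cc(OC)c2OC)[C@H]2C[C@H]2C(=O)[C@@H]3[C@H]1CC=CC3(C)C
F8 | step 14 | C6=C7 trimethylsilyl enol ether of 21 | C[C@@]1(Cc2c(OC)c(OC)cc(OC)c2OC)[C@@H](C)C=C(O[Si](C)(C)C)[C@H]2[C@H]1CCCC2(C)C
F9 | step 14 | trans-fused 8-methyl-7-en-6-one | C[C@@]1(Cc2c(OC)c(OC)cc(OC)c2OC)C(C)=CC(=O)[C@H]2[C@H]1CCCC2(C)C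
F10 | step 14 | 8-methyl-5,7-dien-6-yl triflate | C[C@@]1(Cc2c(OC)c(OC)cc(OC)c2OC)C(C)=CC(OS(=O)(=O)C(F)(F)F)=C2[C@H]1CCCC2(C)C
F11 | step 14 | 8β-methyl-5-en-6-yl triflate | C[C@@]1(Cc2c(OC)c(OC)cc(OC)c2OC)[C@@H](C)CC(OS(=O)(=O)C(F)(F)F)=C2[C@H]1CCCC2(C)C
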